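**The race.** The starting complex has two ways forward. With the incoming ligand it gives the complex with one exchanged, which then equilibrates with the isomer of the product. With itself it gives the self-condensation product. It also slips into the dormant form, which holds it back from both.

in all of them: leaving ligand 0.100 M; time 25 h
- green: starting complex 0.20 M; incoming ligand 0.240 M; temperature 25 °C; everything together at the start
- violet: starting complex 0.20 M; incoming ligand 0.240 M (fed, over 15 h); temperature 25 °C; all else is in the flask from the start; the feed brings no volume worth counting
- teal: starting complex 0.20 M; incoming ligand 0.240 M (fed, over 15 h); the addition at −5 °C, then warmed to 25 °C; the feed brings no volume worth counting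
- ochre: starting complex 0.20 M; incoming ligand 0.240 M (fed, over 1.5 h); temperature 25 °C; all else is in the flask from the start; the feed brings no volume worth counting
- blue: starting complex 0.20 M (fed, over 15 h); incoming ligand 0.240 M; temperature 25 °C; all else is in the flask from the start; the feed brings no volume worth counting

    starting complex + incoming ligand → leaving ligand + complex with one exchanged (k1 = 0.0275 L mol⁻¹ min⁻¹, Ea1 = 77.0 kJ mol⁻¹)
    complex with one exchanged + incoming ligand → leaving ligand + complex with two exchanged (k2 = 0.0164 L mol⁻¹ min⁻¹, Ea2 = 74.0 kJ mol⁻¹)
    complex with two exchanged + incoming ligand → leaving ligand + complex with three exchanged (k3 = 0.00205 L mol⁻¹ min⁻¹, Ea3 = 62.0 kJ mol⁻¹)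
    complex with one exchanged ⇌ isomer of the product (K4 = 2.2, k4 = 0.00614 min⁻¹, Ea4 = 93.0 kJ mol⁻¹, ΔH4 = −30.0 kJ mol⁻¹)
    2 starting complex → self-condensation product (k5 = 0.0371 L mol⁻¹ min⁻¹, Ea5 = 62.0 kJ mol⁻¹)
    starting complex ⇌ dormant form (K6 = 3.8, k6 = 0.0124 min⁻¹, Ea6 = 96.0 kJ mol⁻¹, ΔH6 = 25.0 kJ mol⁻¹)
    (constants at 25 °C)

- percent here means starting complex units held: one self-condensation product counts as two
- a doubled species enters its step squared and goes two at a time
- the list of constants is for 25 °C, to be carried to other temperatures by the activation energies and enthalpies

- the flask with the highest amount of isomer of the product, in percent of the starting complex charged ("all alike" if they lie within 1.5 percentage points) (green / violet / teal / ochre / blue / all alike)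
- final isomer of the product, as a percentage of the starting complex charged, in green
- final isomer of the product, as a percentage of the starting complex charged, in violet
- final isomer of the product, as a percentage of the starting complex charged, in teal
- final isomer of the product, as a percentage of the starting complex charged, in ochre
- final isomer of the product, as a percentage of the starting complex charged, in blue

**Fast rungs.** Take green at its charge and list half-lives. The dormant equilibrium relaxes, both directions counted, in 0.738 h. The first half-life of the starting complex by self-condensation is 1.12 h. That is longer than the dormant relaxation, but close to it, so in green condensation is under way before the dormant form has taken its share. The isomer equilibrium relaxes in 1.29 h.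

**Slow rungs.** After these rungs, two ratios can be frozen. The free starting complex is 0.208 of its pool, the pool being starting complex plus dormant form. The isomer is 0.688 of its own pool, the isomer plus the complex with one exchanged. Exchange, pseudo-first-order at the charged ligand, then gives the first pool a half-life of 8.40 h. The second step drains the second pool with a half-life of 9.39 h. Both are slower than the isomer relaxation, so the isomer follows its pool.

**The selectivity.** The quantity to carry is the selectivity factor S, the rate of exchange over the rate of condensation, both counted in starting complex lost, with the free complex frozen at its share of the pool. S rises with the ligand and falls with the pool. At green's charge the frozen value is 2.13, while at the first moment, before any dormant form exists, it is 0.445.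

**Own reckoning.** The exchanged share of the complex consumed is S over one plus S. Multiplied by the isomer's frozen ratio, this gives 21.2% for green from the first-moment value and 46.8% from the frozen value. Both figures ignore what step two carries on and what stays unreacted, so the reckoning gives no single number for green. It does give an order. Blue starts with full ligand and an empty pool, so S starts high. Violet and teal start with a full pool and no ligand, so S starts at nothing. Ochre takes its ligand in 1.5 h against 15 h, so it lies nearer green. The order is therefore blue, green, ochre, then violet and teal, which this reckoning does not separate.

**The forecast.** It names blue as the highest, with blue 22%, green 20%, ochre 17%, violet 13% and teal 12%. Its grounds are that “Feeding the starting complex keeps it dilute”. Its order matches the reckoning and also places teal last.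

**The result.** Blue leads at 18.8%, over green 15.4%, ochre 13.5%, violet 11.6% and teal 11.1%, so the forecast's choice stands. Blue's lead over green is 3.4 percentage points. With the other amounts and the time held, blue's answer has moved 5 points at a charge of 0.514 M starting complex. Exchanged forms over self-condensation product, in starting complex units, read 3.27 in blue and 1.43 in green at 25.0 h. Teal charged with 0.080 M starting complex, its ligand held, has S higher by a factor of 2.50. That ratio reads 0.592 in teal and 1.50 in the neighbour flask, a factor of 2.53.

The numbers of this flask were set for the occasion, and the outcome is calculated.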